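**Retrosynthetic overview**

1. Atom labels: ring A = C1–C6 (C1 and C6 are the fusion carbons, C4 bears CH3, alkene C4=C5); ring B = C1, C6, C7–C10 (pyran on C7; CH3 and NHCHO on C10); pyran = O, C11–C15 (C11 on C7, Cl on C14).
2. The target comes from the ring A enone (C5 ketone, C3=C4) by reductive 1,3-transposition. The enone comes in one operation from an acyclic keto enal: an amine-catalysed Michael addition makes C1–C6 (closes ring B) and an aldol condensation makes C3–C4 (closes ring A).
3. Enabling feature: in ring A the C4=C5 alkene lies between the methyl-bearing C4 and the fusion carbon C6. At the C5-ketone level C4 and C6 are therefore the two α-carbons of one carbonyl, while C1–C2–C3 is an enal whose β-carbon C1 sits on the fully substituted C10 (no γ-hydrogen). The C7–C10 tether makes both closures six-membered.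
4. The keto enal comes from ozonolysis and Wittig homologation of a diene. C10 is set by vinyl addition to a tert-butanesulfinyl ketimine. C7 and C11 come from the Sharpless epoxide of geraniol, opened at C2 by a copper-catalysed Grignard reaction.
5. Ring order: chlorinated pyran first (oxirane → oxolane → ring expansion with chloride), then ring B and ring A, both in the key step.

Key step: step 13

Remark (assumption): the epoxidation ketone of step 4 is the enantiomer of the usual D-fructose-derived ketone (accessible from L-sorbose) and is taken as available; the two Grignard solutions 3 and 15 are commercial.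

**Step 1**
Reactants: 1 geraniol
Product: 2 [(2S,3S)-3-methyl-3-(4-methylpent-3-en-1-yl)oxiran-2-yl]methanol
Conditions: Ti(OiPr)4 (5 mol %), L-(+)-diethyl tartrate (6 mol %), t-BuOOH, 4 Å MS, CH2Cl2, −20 °C
Reagents that add atoms: tert-butyl hydroperoxide, CC(C)(C)OO
Why: Sharpless asymmetric epoxidation of the allylic alcohol, in which the L-(+)-tartrate titanium complex delivers oxygen to one face of the 2,3-alkene only (the remote alkene is untouched) and so sets both oxirane carbons (future C7 and C11).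

**Step 2**
Reactants: 2 [(2S,3S)-3-methyl-3-(4-methylpent-3-en-1-yl)oxiran-2-yl]methanol; 3 but-3-en-1-ylmagnesium bromide
Product: 4 (2R,3S)-2-(but-3-en-1-yl)-3,7-dimethyloct-6-ene-1,3-diol
Conditions: 3 (3 equiv), CuI (10 mol %), THF, −30 → 0 °C; aq. NH4Cl
Reagents that add atoms: none
Why: Copper-catalysed SN2 opening of the 2,3-epoxy alcohol by the Grignard reagent should occur at C2, the only oxirane carbon that is not fully substituted, with inversion, so C7 is set stereospecifically while the tertiary carbinol C11 keeps its configuration.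

**Step 3**
Reactants: 4 (2R,3S)-2-(but-3-en-1-yl)-3,7-dimethyloct-6-ene-1,3-diol
Product: 5 [(2R,3S)-2-(but-3-en-1-yl)-3-hydroxy-3,7-dimethyloct-6-en-1-yl] 4-methylbenzenesulfonate
Conditions: TsCl, Et3N, DMAP (cat.), CH2Cl2, 0 °C
Reagents that add atoms: 4-methylbenzenesulfonyl chloride, Cc1ccc(cc1)S(Cl)(=O)=O
Why: Selective sulfonylation of the primary hydroxyl beside the unreactive tertiary one; no stereocenter is touched.

**Step 4**
Reactants: 5 [(2R,3S)-2-(but-3-en-1-yl)-3-hydroxy-3,7-dimethyloct-6-en-1-yl] 4-methylbenzenesulfonate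
Product: 7 [(2R)-2-[(2S,5R)-5-(2-hydroxypropan-2-yl)-2-methyloxolan-2-yl]hex-5-en-1-yl] 4-methylbenzenesulfonate, via oxirane 6 (not isolated)
Conditions: L-fructose-derived epoxidation ketone (30 mol %), Oxone (2KHSO5·KHSO4·K2SO4), K2CO3, Bu4NHSO4, MeCN/CH2(OMe)2/aq. Na2B4O7 buffer, 0 °C; extractive work-up, then CSA (10 mol %), CH2Cl2, 0 °C
Reagents that add atoms: potassium peroxymonosulfate (active part of Oxone), [K+].[O-]S(=O)(=O)OO
Why: Shi epoxidation, in which the chiral dioxirane should epoxidise the electron-rich trisubstituted alkene (not the monosubstituted one) under catalyst control to the (S)-oxirane, followed by acid-catalysed 5-exo-tet opening by the tertiary hydroxyl at the secondary oxirane carbon with inversion, which fixes C14 and places the hydroxypropyl group cis to the C7 branch.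

**Step 5**
Reactants: 7 [(2R)-2-[(2S,5R)-5-(2-hydroxypropan-2-yl)-2-methyloxolan-2-yl]hex-5-en-1-yl] 4-methylbenzenesulfonate
Product: 9 [(2R)-2-[(2S,5S)-5-chloro-2,6,6-trimethyloxan-2-yl]hex-5-en-1-yl] 4-methylbenzenesulfonate, via tertiary chloride 8 (not isolated)
Conditions: HCl (4 M in 1,4-dioxane), ZnCl2 (20 mol %), CH2Cl2, 0 °C → rt
Reagents that add atoms: hydrogen chloride, Cl
Why: Ring expansion of a 2-(1-hydroxyalkyl)oxolane through a bicyclic oxonium ion, in which ionisation of the tertiary alcohol is assisted by the ring oxygen, chloride opens the ion at the secondary carbon C14 with inversion (chlorine cis to the C7 branch), and the tertiary chloride 8 from attack at the other carbon should re-ionise under ZnCl2 and be funnelled to 9, whose axial C–Cl bond has no antiperiplanar C–O bond.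

**Step 6**
Reactants: 9 [(2R)-2-[(2S,5S)-5-chloro-2,6,6-trimethyloxan-2-yl]hex-5-en-1-yl] 4-methylbenzenesulfonate; 10 2-bromobut-1-ene
Product: 12 (2S,5S)-5-chloro-2,6,6-trimethyl-2-[(5R)-3-methylidenenon-8-en-5-yl]oxane, via Grignard reagent 11 (not isolated)
Conditions: 10, Mg, THF, 40 °C; then 9, Li2CuCl4 (5 mol %), THF, −20 → 0 °C
Reagents that add atoms: none
Why: Kochi-type copper-catalysed coupling of the alkenyl Grignard reagent with the primary tosylate (SN2 at C6) installs the 1,1-disubstituted alkene that masks the ethyl ketone, while the hindered secondary chloride and the terminal alkene should not react; no stereocenter is touched.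

**Step 7**
Reactants: 12 (2S,5S)-5-chloro-2,6,6-trimethyl-2-[(5R)-3-methylidenenon-8-en-5-yl]oxane
Product: 13 (5R)-5-[(2S,5S)-5-chloro-2,6,6-trimethyloxan-2-yl]-7-methylidenenonan-2-one
Conditions: PdCl2 (10 mol %), CuCl (20 mol %), O2 (1 atm), DMF/H2O 7:1, rt
Reagents that add atoms: water, O
Why: Tsuji–Wacker oxidation is selective for the monosubstituted terminal alkene and should leave the 1,1-disubstituted alkene, so only the methyl ketone at C10 is unveiled.

**Step 8**
Reactants: 13 (5R)-5-[(2S,5S)-5-chloro-2,6,6-trimethyloxan-2-yl]-7-methylidenenonan-2-one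
Product: 14 (R)-N-[(2E,5R)-5-[(2S,5S)-5-chloro-2,6,6-trimethyloxan-2-yl]-7-methylidenenonan-2-ylidene]-2-methylpropane-2-sulfinamide
Conditions: (R)-t-BuS(O)NH2, Ti(OEt)4, THF, 65 °C
Reagents that add atoms: (R)-2-methylpropane-2-sulfinamide, CC(C)(C)[S@@](=O)N
Why: Ti(OEt)4-mediated condensation (Lewis acid and water scavenger) should give the N-sulfinyl ketimine, mainly as the E isomer with sulfur anti to the longer chain.

**Step 9**
Reactants: 14 (R)-N-[(2E,5R)-5-[(2S,5S)-5-chloro-2,6,6-trimethyloxan-2-yl]-7-methylidenenonan-2-ylidene]-2-methylpropane-2-sulfinamide; 15 ethenylmagnesium bromide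
Product: 16 (R)-N-[(3R,6R)-6-[(2S,5S)-5-chloro-2,6,6-trimethyloxan-2-yl]-3-methyl-8-methylidenedec-1-en-3-yl]-2-methylpropane-2-sulfinamide
Conditions: 15 (3 equiv), CH2Cl2/toluene, −78 → −40 °C; aq. NH4Cl
Reagents that add atoms: none
Why: 1,2-Addition of the Grignard reagent to the tert-butanesulfinyl ketimine through a six-membered chelate (magnesium on the sulfinyl oxygen, non-coordinating solvent) should deliver the vinyl group to one face of the E-ketimine and set the α-tertiary amine center C10 under auxiliary control.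

**Step 10**
Reactants: 16 (R)-N-[(3R,6R)-6-[(2S,5S)-5-chloro-2,6,6-trimethyloxan-2-yl]-3-methyl-8-methylidenedec-1-en-3-yl]-2-methylpropane-2-sulfinamide
Product: 18 N-[(3R,6R)-6-[(2S,5S)-5-chloro-2,6,6-trimethyloxan-2-yl]-3-methyl-8-methylidenedec-1-en-3-yl]formamide, via ammonium chloride 17 (not isolated)
Conditions: HCl (4 M in 1,4-dioxane, 2 equiv), MeOH, 0 °C; evaporate; then Et3N, HCO2CH2CF3, THF, 50 °C
Reagents that add atoms: 2,2,2-trifluoroethyl formate, O=COCC(F)(F)F
Why: Acidic methanolysis cleaves the N–S bond of the sulfinamide and the freed hindered amine is N-formylated by the activated formate ester; the quaternary center is not affected.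

**Step 11**
Reactants: 18 N-[(3R,6R)-6-[(2S,5S)-5-chloro-2,6,6-trimethyloxan-2-yl]-3-methyl-8-methylidenedec-1-en-3-yl]formamide
Product: 19 N-[(2R,5R)-5-[(2S,5S)-5-chloro-2,6,6-trimethyloxan-2-yl]-2-methyl-1,7-dioxononan-2-yl]formamide
Conditions: O3, CH2Cl2/MeOH, −78 °C; then PPh3, −78 °C → rt
Reagents that add atoms: ozone, [O-][O+]=O
Why: Ozonolysis with reductive work-up cleaves both remaining alkenes at once, the vinyl group to the aldehyde C1 and the 1,1-disubstituted alkene to the ethyl ketone C5; the aldehyde is α-quaternary and cannot epimerise.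

**Step 12**
Reactants: 19 N-[(2R,5R)-5-[(2S,5S)-5-chloro-2,6,6-trimethyloxan-2-yl]-2-methyl-1,7-dioxononan-2-yl]formamide; 20 (triphenyl-λ5-phosphanylidene)acetaldehyde
Product: 21 N-[(2E,4R,7R)-7-[(2S,5S)-5-chloro-2,6,6-trimethyloxan-2-yl]-4-methyl-1,9-dioxoundec-2-en-4-yl]formamide
Conditions: 20 (1.2 equiv), toluene, 80 °C
Reagents that add atoms: none
Why: Wittig olefination with the stabilised ylide is selective for the aldehyde over the ketone and should give the (E)-enal.

**Step 13**
Reactants: 21 N-[(2E,4R,7R)-7-[(2S,5S)-5-chloro-2,6,6-trimethyloxan-2-yl]-4-methyl-1,9-dioxoundec-2-en-4-yl]formamide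
Product: 24 N-[(1R,4R,4aR,8aS)-4-[(2S,5S)-5-chloro-2,6,6-trimethyloxan-2-yl]-1,6-dimethyl-5-oxo-1,2,3,4,4a,5,8,8a-octahydronaphthalen-1-yl]formamide, via keto aldehyde 22 (not isolated), via hydroxy ketone 23 (not isolated)
Conditions: (R)-α,α-diphenylprolinol trimethylsilyl ether (20 mol %), PhCO2H (40 mol %), toluene, rt → 50 °C
Reagents that add atoms: none
Why: The secondary amine condenses with the enal to an iminium ion, the C6 enol terminus of the ethyl ketone adds to its β-carbon C1 (Michael addition), and the freed aldehyde, again as its iminium ion, is attacked by the C4 enol terminus, after which loss of amine and water gives the 2-methylcyclohex-2-enone of ring A; the closest known reaction type is the amine-catalysed Michael addition/aldol condensation of a ketone with an enal (a Robinson-type annulation in its three-plus-three form). Ring B closes in the 6-exo-trig mode (C6 onto C1; attack through C4 would need an eight-membered ring) and ring A in the 6-(enolexo)-exo-trig mode (C4 onto C3; C6 onto C3 would need a four-membered ring), so ring size fixes the constitution. C1 is set by the catalyst: the diaryl(silyloxy)methyl group of the (R)-catalyst shields one face of the E, s-trans iminium ion, so C6 should bond to the face of C1 that places C2 axial on the chair of ring B (pyran at C7 equatorial, C10 methyl axial), cis to the C10 nitrogen. C6 is α to the C5 ketone and should epimerise under the reaction conditions to the equatorial acyl arrangement trans to the C7 pyran, the only one that keeps the bulky C7 group equatorial in the cis-fused product. The step needs facial selectivity at C1 against an expected small substrate preference for the trans-fused epimer, which the catalyst has to override, and iminium rather than dienamine reactivity, which the fully substituted C10 (no γ-hydrogen) secures. The formamide, the alkyl chloride and the cyclic ether should be inert to the weakly acidic amine conditions.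

**Step 14**
Reactants: 24 N-[(1R,4R,4aR,8aS)-4-[(2S,5S)-5-chloro-2,6,6-trimethyloxan-2-yl]-1,6-dimethyl-5-oxo-1,2,3,4,4a,5,8,8a-octahydronaphthalen-1-yl]formamide
Product: 25 N-[(1R,4R,4aR,8aS)-4-[(2S,5S)-5-chloro-2,6,6-trimethyloxan-2-yl]-1,6-dimethyl-5-[2-(4-methylbenzenesulfonyl)hydrazinylidene]-1,2,3,4,4a,5,8,8a-octahydronaphthalen-1-yl]formamide
Conditions: TsNHNH2, AcOH (cat.), EtOH, 50 °C
Reagents that add atoms: 4-methylbenzenesulfonohydrazide, Cc1ccc(cc1)S(=O)(=O)NN
Why: Condensation of the enone carbonyl with the sulfonyl hydrazide gives the α,β-unsaturated tosylhydrazone; C6, the only enolisable stereocenter, already has its preferred configuration.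

**Step 15**
Reactants: 25 N-[(1R,4R,4aR,8aS)-4-[(2S,5S)-5-chloro-2,6,6-trimethyloxan-2-yl]-1,6-dimethyl-5-[2-(4-methylbenzenesulfonyl)hydrazinylidene]-1,2,3,4,4a,5,8,8a-octahydronaphthalen-1-yl]formamide
Product: 26 N-[(1R,4R,4aR,8aS)-4-[(2S,5S)-5-chloro-2,6,6-trimethyloxan-2-yl]-1,6-dimethyl-1,2,3,4,4a,7,8,8a-octahydronaphthalen-1-yl]formamide
Conditions: catecholborane, CHCl3, 0 °C; then NaOAc·3H2O, 60 °C
Reagents that add atoms: none
Why: Alkene-transposing tosylhydrazone reduction (Kabalka reduction): hydride adds to C=N, loss of sulfinate gives an allylic diazene, and its retro-ene loss of N2 delivers hydrogen to C3 and moves the double bond to C4=C5; no stereocenter is formed and C6 is retained.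

**Compound list**

1 | geraniol, (2E)-3,7-dimethylocta-2,6-dien-1-ol | CC(C)=CCC/C(C)=C/CO | starting material
2 | [(2S,3S)-3-methyl-3-(4-methylpent-3-en-1-yl)oxiran-2-yl]methanol | CC(C)=CCC[C@]1(C)O[C@H]1CO | intermediate
3 | but-3-en-1-ylmagnesium bromide | C=CCC[Mg]Br | starting material
4 | (2R,3S)-2-(but-3-en-1-yl)-3,7-dimethyloct-6-ene-1,3-diol | C=CCC[C@H](CO)[C@@](C)(O)CCC=C(C)C | intermediate
5 | [(2R,3S)-2-(but-3-en-1-yl)-3-hydroxy-3,7-dimethyloct-6-en-1-yl] 4-methylbenzenesulfonate | C=CCC[C@H](COS(=O)(=O)c1ccc(C)cc1)[C@@](C)(O)CCC=C(C)C | intermediate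
6 | [(2R,3S)-2-(but-3-en-1-yl)-5-[(2S)-3,3-dimethyloxiran-2-yl]-3-hydroxy-3-methylpentyl] 4-methylbenzenesulfonate | C=CCC[C@H](COS(=O)(=O)c1ccc(C)cc1)[C@@](C)(O)CC[C@@H]2OC2(C)C | intermediate
7 | [(2R)-2-[(2S,5R)-5-(2-hydroxypropan-2-yl)-2-methyloxolan-2-yl]hex-5-en-1-yl] 4-methylbenzenesulfonate | C=CCC[C@H](COS(=O)(=O)c1ccc(C)cc1)[C@]2(C)CC[C@@H](O2)C(C)(C)O | intermediate
8 | [(2R)-2-[(2S,5R)-5-(2-chloropropan-2-yl)-2-methyloxolan-2-yl]hex-5-en-1-yl] 4-methylbenzenesulfonate | C=CCC[C@H](COS(=O)(=O)c1ccc(C)cc1)[C@]2(C)CC[C@@H](O2)C(C)(C)Cl | intermediate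
9 | [(2R)-2-[(2S,5S)-5-chloro-2,6,6-trimethyloxan-2-yl]hex-5-en-1-yl] 4-methylbenzenesulfonate | C=CCC[C@H](COS(=O)(=O)c1ccc(C)cc1)[C@]2(C)CC[C@H](Cl)C(C)(C)O2 | intermediate
10 | 2-bromobut-1-ene | CCC(Br)=C | starting material
11 | but-1-en-2-ylmagnesium bromide | CCC(=C)[Mg]Br | intermediate
12 | (2S,5S)-5-chloro-2,6,6-trimethyl-2-[(5R)-3-methylidenenon-8-en-5-yl]oxane | C=CCC[C@H](CC(=C)CC)[C@]1(C)CC[C@H](Cl)C(C)(C)O1 | intermediate
13 | (5R)-5-[(2S,5S)-5-chloro-2,6,6-trimethyloxan-2-yl]-7-methylidenenonan-2-one | CC(=O)CC[C@H](CC(=C)CC)[C@]1(C)CC[C@H](Cl)C(C)(C)O1 | intermediate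
14 | (R)-N-[(2E,5R)-5-[(2S,5S)-5-chloro-2,6,6-trimethyloxan-2-yl]-7-methylidenenonan-2-ylidene]-2-methylpropane-2-sulfinamide | CC(C)(C)[S@@](=O)/N=C(\C)CC[C@H](CC(=C)CC)[C@]1(C)CC[C@H](Cl)C(C)(C)O1 | intermediate
15 | ethenylmagnesium bromide | C=C[Mg]Br | starting material
16 | (R)-N-[(3R,6R)-6-[(2S,5S)-5-chloro-2,6,6-trimethyloxan-2-yl]-3-methyl-8-methylidenedec-1-en-3-yl]-2-methylpropane-2-sulfinamide | C=C[C@](C)(N[S@](=O)C(C)(C)C)CC[C@H](CC(=C)CC)[C@]1(C)CC[C@H](Cl)C(C)(C)O1 | intermediate
17 | (3R,6R)-6-[(2S,5S)-5-chloro-2,6,6-trimethyloxan-2-yl]-3-methyl-8-methylidenedec-1-en-3-aminium chloride | C=C[C@](C)([NH3+])CC[C@H](CC(=C)CC)[C@]1(C)CC[C@H](Cl)C(C)(C)O1.[Cl-] | intermediate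
18 | N-[(3R,6R)-6-[(2S,5S)-5-chloro-2,6,6-trimethyloxan-2-yl]-3-methyl-8-methylidenedec-1-en-3-yl]formamide | C=C[C@](C)(NC=O)CC[C@H](CC(=C)CC)[C@]1(C)CC[C@H](Cl)C(C)(C)O1 | intermediate
19 | N-[(2R,5R)-5-[(2S,5S)-5-chloro-2,6,6-trimethyloxan-2-yl]-2-methyl-1,7-dioxononan-2-yl]formamide | O=C[C@](C)(NC=O)CC[C@H](CC(=O)CC)[C@]1(C)CC[C@H](Cl)C(C)(C)O1 | intermediate
20 | (triphenyl-λ5-phosphanylidene)acetaldehyde | O=CC=P(c1ccccc1)(c1ccccc1)c1ccccc1 | starting material
21 | N-[(2E,4R,7R)-7-[(2S,5S)-5-chloro-2,6,6-trimethyloxan-2-yl]-4-methyl-1,9-dioxoundec-2-en-4-yl]formamide | O=C/C=C/[C@](C)(NC=O)CC[C@H](CC(=O)CC)[C@]1(C)CC[C@H](Cl)C(C)(C)O1 | intermediate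
22 | N-[(1R,2S,3R,4R)-4-[(2S,5S)-5-chloro-2,6,6-trimethyloxan-2-yl]-1-methyl-2-(2-oxoethyl)-3-propanoylcyclohexyl]formamide | CCC(=O)[C@H]1[C@H]([C@]2(C)CC[C@H](Cl)C(C)(C)O2)CC[C@@](C)(NC=O)[C@H]1CC=O | intermediate
23 | N-[(1R,4R,4aR,8aS)-4-[(2S,5S)-5-chloro-2,6,6-trimethyloxan-2-yl]-7-hydroxy-1,6-dimethyl-5-oxodecahydronaphthalen-1-yl]formamide (configuration at C3 and C4 of ring A not fixed) | CC1C(O)C[C@H]2[C@@H](C1=O)[C@H]([C@]3(C)CC[C@H](Cl)C(C)(C)O3)CC[C@@]2(C)NC=O | intermediate
24 | N-[(1R,4R,4aR,8aS)-4-[(2S,5S)-5-chloro-2,6,6-trimethyloxan-2-yl]-1,6-dimethyl-5-oxo-1,2,3,4,4a,5,8,8a-octahydronaphthalen-1-yl]formamide | CC1=CC[C@H]2[C@@H](C1=O)[C@H]([C@]3(C)CC[C@H](Cl)C(C)(C)O3)CC[C@@]2(C)NC=O | intermediate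
25 | N-[(1R,4R,4aR,8aS)-4-[(2S,5S)-5-chloro-2,6,6-trimethyloxan-2-yl]-1,6-dimethyl-5-[2-(4-methylbenzenesulfonyl)hydrazinylidene]-1,2,3,4,4a,5,8,8a-octahydronaphthalen-1-yl]formamide (C=N geometry not fixed) | CC1=CC[C@H]2[C@@H](C1=NNS(=O)(=O)c4ccc(C)cc4)[C@H]([C@]3(C)CC[C@H](Cl)C(C)(C)O3)CC[C@@]2(C)NC=O | intermediate
26 | N-[(1R,4R,4aR,8aS)-4-[(2S,5S)-5-chloro-2,6,6-trimethyloxan-2-yl]-1,6-dimethyl-1,2,3,4,4a,7,8,8a-octahydronaphthalen-1-yl]formamide | CC1=C[C@H]2[C@H]([C@]3(C)CC[C@H](Cl)C(C)(C)O3)CC[C@@](C)(NC=O)[C@H]2CC1 | target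

**Step count and risks**

Total step count: 15. Longest linear sequence: 15 steps (geraniol 1 to target 26); 3, 10, 15 and 20 are commercial.

Steps most likely to fail:

1. Step 13 (key step). Facial selectivity at C1 may be poor, because the chair transition state with C2 equatorial (leading to the trans-fused C1 epimer) is expected to be slightly favoured by the substrate and the catalyst must override it. The unactivated ketone may also enolise too slowly to engage the iminium ion. The fallback makes the two bonds one after the other under substrate control; it sets out from keto aldehyde 19 and comes back at enone 24. Intramolecular aldol condensation of 19 (piperidine, AcOH, benzene, reflux; only the ketone can enolise, since the aldehyde is α-quaternary) should give N-[(1R,4R)-4-[(2S,5S)-5-chloro-2,6,6-trimethyloxan-2-yl]-1-methyl-3-propanoylcyclohex-2-en-1-yl]formamide F1. Hosomi–Sakurai conjugate allylation of F1 (allyltrimethylsilane, TiCl4, CH2Cl2, −78 °C) should deliver the allyl group axially to C1, anti to the axial C10 methyl group, and after protonation at C6 give N-[(1R,2S,3R,4R)-4-[(2S,5S)-5-chloro-2,6,6-trimethyloxan-2-yl]-1-methyl-2-(prop-2-en-1-yl)-3-propanoylcyclohexyl]formamide F2. Ozonolysis of F2 (O3, then PPh3) gives keto aldehyde 22, which is closed to 24 by aldol condensation (pyrrolidine, AcOH, benzene, 60 °C).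

2. Step 5. The oxonium ion may be captured at the tertiary carbon without later equilibration, may lose a proton to an isopropenyl ether, or the tertiary C11–O bond may ionise in acid and scramble C11. The fallback builds the chlorinated oxane directly by chloronium-induced cyclisation; it sets out from tosylate 5 and comes back at 9. Treatment of 5 with Et2SCl·SbCl6 (chlorodiethylsulfonium hexachloroantimonate) in MeNO2 at −25 °C should give 6-endo chloroetherification at the trisubstituted alkene (Markovnikov attack of the tertiary hydroxyl). Selectivity at the chlorine-bearing carbon is then only substrate-controlled, so 9 would have to be separated from its epimer [(2R)-2-[(2S,5R)-5-chloro-2,6,6-trimethyloxan-2-yl]hex-5-en-1-yl] 4-methylbenzenesulfonate F3.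

3. Step 9. Diastereoselectivity may be eroded by E/Z isomerism of the methyl alkyl ketimine, and the basic Grignard reagent may deprotonate the ketimine instead of adding. The fallback uses a slim, much less basic alkynyl nucleophile and a later semi-hydrogenation; it sets out from ketimine 14 and comes back at formamide 18. Addition of ethynylmagnesium bromide (CH2Cl2/THF, −78 → −20 °C) should give (R)-N-[(3R,6R)-6-[(2S,5S)-5-chloro-2,6,6-trimethyloxan-2-yl]-3-methyl-8-methylidenedec-1-yn-3-yl]-2-methylpropane-2-sulfinamide F4. Cleavage with HCl in MeOH gives (3R,6R)-6-[(2S,5S)-5-chloro-2,6,6-trimethyloxan-2-yl]-3-methyl-8-methylidenedec-1-yn-3-aminium chloride F5, and formylation (Et3N, HCO2CH2CF3, THF, 50 °C) gives N-[(3R,6R)-6-[(2S,5S)-5-chloro-2,6,6-trimethyloxan-2-yl]-3-methyl-8-methylidenedec-1-yn-3-yl]formamide F6. Semi-hydrogenation of F6 (H2, Pd/CaCO3 poisoned with Pb(OAc)2, quinoline, EtOAc) reduces only the alkyne and gives 18.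

**Further compounds**

F1 | step 13 | N-[(1R,4R)-4-[(2S,5S)-5-chloro-2,6,6-trimethyloxan-2-yl]-1-methyl-3-propanoylcyclohex-2-en-1-yl]formamide | CCC(=O)C1=C[C@](C)(NC=O)CC[C@H]1[C@]2(C)CC[C@H](Cl)C(C)(C)O2
F2 | step 13 | N-[(1R,2S,3R,4R)-4-[(2S,5S)-5-chloro-2,6,6-trimethyloxan-2-yl]-1-methyl-2-(prop-2-en-1-yl)-3-propanoylcyclohexyl]formamide | CCC(=O)[C@H]1[C@H]([C@]2(C)CC[C@H](Cl)C(C)(C)O2)CC[C@@](C)(NC=O)[C@H]1CC=C
F3 | step 5 | [(2R)-2-[(2S,5R)-5-chloro-2,6,6-trimethyloxan-2-yl]hex-5-en-1-yl] 4-methylbenzenesulfonate | C=CCC[C@H](COS(=O)(=O)c1ccc(C)cc1)[C@]2(C)CC[C@@H](Cl)C(C)(C)O2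
F4 | step 9 | (R)-N-[(3R,6R)-6-[(2S,5S)-5-chloro-2,6,6-trimethyloxan-2-yl]-3-methyl-8-methylidenedec-1-yn-3-yl]-2-methylpropane-2-sulfinamide | C#C[C@](C)(N[S@](=O)C(C)(C)C)CC[C@H](CC(=C)CC)[C@]1(C)CC[C@H](Cl)C(C)(C)O1
F5 | step 9 | (3R,6R)-6-[(2S,5S)-5-chloro-2,6,6-trimethyloxan-2-yl]-3-methyl-8-methylidenedec-1-yn-3-aminium chloride | C#C[C@](C)([NH3+])CC[C@H](CC(=C)CC)[C@]1(C)CC[C@H](Cl)C(C)(C)O1.[Cl-]
F6 | step 9 | N-[(3R,6R)-6-[(2S,5S)-5-chloro-2,6,6-trimethyloxan-2-yl]-3-methyl-8-methylidenedec-1-yn-3-yl]formamide | C#C[C@](C)(NC=O)CC[C@H](CC(=C)CC)[C@]1(C)CC[C@H](Cl)C(C)(C)O1
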